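**Conventions, checks and assumptions**

- Numbering is that of the daucane skeleton. Ring A = C1–C5 and ring B = C1, C5–C10. C11–C13 are the isopropyl group on C4, C14 is the carbon on C8 and C15 is the methyl on C1. β is the face of C15 and α the opposite face.
- The target is (1R,4R,5S,6S,9S): 4β-OH, 5α-H, 6α-O-acyl, 9α-OH.
- Structure check: an acetoxypyranone with an (R)-configured carbinol carbon C4, and a cycloadduct with the C5–O–C9 bridge on the α-face and C15 on the β-face, correspond centre for centre to the target. No descriptor needs changing.
- Two chemical corrections to the design are made. (a) A 3-(silyloxymethyl)furan is deprotonated at C2, next to its side chain, and not at C5, so the 2,4-substitution pattern is secured in another way (step 6). (b) The cycloaddition precursor carries a free tertiary hydroxyl on C4 instead of a silyl ether; the reasons are in the second section.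
- Assumption: the catalytic asymmetric epoxidation of step 2 is taken to deliver 5 in high enantiomeric purity. C4 is the only centre set by a chiral reagent and it relays its configuration to all the others.

## Structural features

The target is a daucane sesquiterpenoid: a cyclopentane (ring A, C1–C5) trans-fused through the C1–C5 bond to a cycloheptane (ring B, C1, C5–C10), esterified at O6 with vanillic acid. Four of its five stereocentres are contiguous: the quaternary C1 (methyl), the ring-fusion methine C5, the fully substituted carbinol C4 (hydroxyl and isopropyl) and the acyloxy carbon C6. The fifth, the allylic carbinol C9, lies across ring B next to the exocyclic C8=C14 methylene. The C15 methyl and the 4-hydroxyl are on the β-face; H5, O6, O9 and the isopropyl group are on the α-face. The fragile parts are the allylic alcohol with its 1,1-disubstituted alkene (ionisation, migration of the double bond into the ring), the hindered ester that sits 1,3 to a tertiary alcohol, and the free phenol. At the ketone stage there is also a β-hydroxy ketone that can undergo retro-aldol cleavage and a β,γ-unsaturated ketone that can conjugate. The real difficulty is the seven-membered ring: it carries oxygen at C6 and C9 on the same face and an exocyclic alkene, and it is fused to a ring holding a quaternary carbon and a tertiary carbinol on either side of C5. The key step uses the fact that C5–C6(O)–C7–C8–C9(O) is the carbon chain of a 3-oxidopyrylium whose ring oxygen can span C5 and C9 on the α-face, where O9 and H5 end up. The two remaining ring-B atoms, C1 and C10, form an alkene held to C4 by C2–C3.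

## Logic of the disconnections

**30 ⇒ 29.** The two O–Si bonds (phenol and O9) are cut last. Buffered fluoride is the mildest way to reveal a phenol and an allylic alcohol beside an ester. The forward step must cleave both silyl ethers in one operation without acyl migration.

**29 ⇒ 24 + 27 (27 ⇒ 25).** The acyl C–O bond at O6 is cut, which separates the aromatic part and makes the end convergent. The forward step needs O6 to be the only hydroxyl that can be acylated. In 24, O9 is silylated and O4 is tertiary; in 27 the phenol is masked.

**24 ⇒ 23 ⇒ 22.** The C6–H bond is cut (carbinol back to ketone), then the O9–Si bond. The C6 ketone is the function the ylide delivers, and it is needed to open the bridge. The forward reduction must bring hydride to the β-face of C6, which is the face of the free 4-hydroxyl. O9 must be masked while it is still the only reactive hydroxyl.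

**22 ⇒ 20.** In the backward sense, the C5–H and one C7–H are removed and the C5–O (to O9) and C14–OAc bonds are restored. The flexible hydroxy ketone becomes a rigid oxabicycle, in which the O9/H5 relationship is a ring and the exocyclic methylene is an enone with an allylic acetate. The forward reduction must break C5–O and C14–O but not C9–O, and must protonate C5 on the α-face.

**20 ⇒ 18 (through 19).** The C1–C5 and C9–C10 bonds are cut. This removes both carbocycles and three stereocentres and leaves a monocyclic pyranone with one stereocentre in its side chain. The forward step needs the alkene to add to one face of the ylide. For this reason 18 carries a free 4-hydroxyl. It can hydrogen-bond to the oxido oxygen and so fix the side-chain conformation. It later directs the C6 reduction. It also avoids a silyl group that could migrate to the neighbouring carbinol oxygen.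

**18 ⇒ 17 ⇒ 15.** The two acetates are removed and the pyranone is traced back to a 2-furylcarbinol with a hydroxymethyl group at the furan 4-position (C14). The forward oxidation must attack the furan and leave the 1,1-disubstituted alkene and three hydroxyls alone.

**15 ⇒ 13 ⇒ 9 + 10.** The C5–C6 bond (carbinol carbon to furan C2) is cut, giving a convergent union of an α-oxygenated aldehyde with a furan. The forward step needs metalation of 10 at C5 of the furan only. C14 is carried at the aldehyde level, masked in the flask as a hemiaminal alkoxide that also blocks C2.

**9 ⇒ 8 ⇒ 7 ⇒ 5 + 6; 5 ⇒ 4; 4 ⇒ 1 + 2.** The C2–C3 bond is cut at an epoxide CH2, the epoxide oxygen is removed and the isopropyl–C4 bond is cut. C4 is thus made by asymmetric epoxidation of a 2-substituted allylic alcohol built in one step from 1 and 2. The forward steps need opening of 5 at the CH2 terminus only and oxidation of the primary position of 7 only. A monoterpene tertiary alcohol from the chiral pool that already holds this centre was weighed as the source of C4. It was set aside because one ring carbon would have to be excised and another added, which costs about three more steps.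

## Other disconnections considered

**Alternative 1:** The cut is the C1–C5 bond, with C5 brought in as a carbene carbon on the C4 ketone. In the forward step the isopropyl ketone A2 reacts with a lithiated silyl diazomethane to give an alkylidene carbene at C5. The carbene inserts into the tertiary C1–H bond with retention and gives the cyclopentene A1.
- In its favour: the quaternary centre comes stereospecifically from an existing C–H stereocentre, a tertiary C–H bond is the best site for such insertion, and A2 is a few routine steps from a commercial acyclic terpene alcohol.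
- Against it here: A1 holds only ring A and one stereocentre. The C4=C5 alkene must still be turned into the 4β-carbinol and the 5α-H with a bond from C5 to C6, under control from C1 alone, where methyl and a two-carbon chain differentiate the faces poorly. All of ring B, with both oxygens and the methylene, remains to be built and closed.
- Comparison: on structure the chosen step does more, forming two rings, three stereocentres and the full oxygen pattern of ring B. On mechanism, alternative 1 is the better of the two in predictability, because insertion with retention leaves no facial question, whereas the cycloaddition depends on a conformational bias. On step economy it is clearly longer after the key step.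

**Alternative 2:** The cuts are C7–C8 and C1–C10. In the forward step a chiral dirhodium tetracarboxylate (divalent rhodium) transfers the vinylcarbenoid of A5 to the vinyl group of diene A4. The resulting cis-divinylcyclopropane undergoes Cope rearrangement to the cycloheptadiene A3.
- In its favour: it is catalytic and convergent. Ring B and the quaternary C1 form in one stereospecific tandem event and C14 arrives as the ester carbon. The C5=C6 alkene of A3 allows a syn hydroboration that would place H5 and O6 on the same face in one step; on this point it is better than the enolate protonation and ketone reduction of the chosen plan.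
- Against it here: A4 must first be made enantioenriched with C4 in place and carries a tetrasubstituted ring alkene, so the Cope step must form a quaternary centre. The face of the diene is chosen by an interplay of C4 and catalyst that may be mismatched. A3 has no oxygen at C9, so the C8=C9 enoate must be reduced and transposed to the 9α-carbinol with C8=C14 under stereocontrol. A5 is unstable and must be used fresh.
- Comparison: for ring B and C1 the two key steps are equal, and both are concerted with geometry-controlled relative configuration. The chosen step also closes ring A and installs O9. Step economy is similar or slightly worse for alternative 2.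

**Alternative 3:** The cuts are C1–C15 and C5–C6. In the forward step a copper-catalysed asymmetric conjugate addition of a methylaluminium reagent to the enone A7 forms the quaternary centre. The aluminium enolate is trapped at C5 by a one-carbon aldehyde electrophile to give A6.
- In its favour: the quaternary centre is under catalyst control, three components are joined, and C9 and the isopropenyl unit come in a separate fragment. A later carbonyl-ene closure of the C6 aldehyde onto the isopropenyl group would give the 6-hydroxyl, the C7 methylene and C8=C14 directly; in functional-group economy of ring B this is better than the chosen plan.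
- Against it here: cyclopentenones are demanding substrates for this addition. Trapping a hindered enolate next to a new quaternary carbon is slow, and methyl and a CH2R group on C1 differentiate the faces of C5 only weakly. A6 is a β-hydroxy ketone prone to retro-aldol cleavage and dehydration. A7 needs its own asymmetric synthesis. The seven-membered ene closure and its selectivity at C6 are further open questions.
- Comparison: on structure the chosen step sets more centres at once and locks them in a bicycle, whereas alternative 3 spreads control over four separate events. Step counts are probably comparable.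

Key step: step 10

## Route

Step 1
Reactants: 1 prop-2-yn-1-ol; 2 isopropylmagnesium chloride
Product: 4 2-isopropylprop-2-en-1-ol, via alkenylmagnesium alkoxide 3 (not isolated)
Conditions: 2 (3 equiv), CuI (10 mol%), Et2O/toluene, −10 °C → rt; aq NH4Cl
Reagents that add atoms: none
Why: Copper-catalysed carbomagnesiation of the magnesium alkoxide of a propargylic alcohol: the alkyl group adds to the internal carbon and magnesium to the terminus, held as a five-membered chelate, and protonolysis should give the 2-substituted allylic alcohol; no stereocentre is formed.

Step 2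
Reactants: 4 2-isopropylprop-2-en-1-ol
Product: 5 (R)-(2-isopropyloxiran-2-yl)methanol
Conditions: Ti(OiPr)4 (10 mol%), D-(−)-diethyl tartrate (12 mol%), t-BuOOH, 4 Å MS, CH2Cl2, −20 °C
Reagents that add atoms: tert-butyl hydroperoxide, CC(C)(C)OO
Why: Katsuki–Sharpless asymmetric epoxidation, for which 2-substituted allylic alcohols are good substrates; by the empirical face rule the D-(−)-tartrate catalyst should deliver oxygen to the face that gives the (R)-epoxide (the L-(+) ligand would give S), and this sets C4.

Step 3
Reactants: 5 (R)-(2-isopropyloxiran-2-yl)methanol; 6 2-methylallylmagnesium chloride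
Product: 7 (R)-2-isopropyl-5-methylhex-5-ene-1,2-diol
Conditions: 6 (3 equiv), CuI (10 mol%), THF, −40 → 0 °C; aq NH4Cl
Reagents that add atoms: none
Why: Copper-catalysed SN2 opening of the epoxide at its unhindered CH2 terminus by a symmetrical allyl nucleophile; the C–O bond at the quaternary carbon is untouched, so C4 is retained, and Payne rearrangement of the alkoxide is degenerate here and returns the same enantiomer.

Step 4
Reactants: 7 (R)-2-isopropyl-5-methylhex-5-ene-1,2-diol
Product: 8 (R)-2-isopropyl-5-methyl-1,2-bis(trimethylsilyloxy)hex-5-ene
Conditions: TMSOTf (2.5 equiv), 2,6-lutidine, CH2Cl2, −78 → 0 °C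
Reagents that add atoms: trimethylsilyl triflate, C[Si](C)(C)OS(=O)(=O)C(F)(F)F
Why: Silyl triflate with a hindered pyridine base silylates both the primary and the hindered tertiary hydroxyl; the stereocentre is not involved.

Step 5
Reactants: 8 (R)-2-isopropyl-5-methyl-1,2-bis(trimethylsilyloxy)hex-5-ene
Product: 9 (R)-2-isopropyl-5-methyl-2-(trimethylsilyloxy)hex-5-enal
Conditions: (COCl)2, DMSO, CH2Cl2, −78 → −30 °C; Et3N, −78 → 0 °C
Reagents that add atoms: none
Why: Swern oxidation applied to a bis-silyl ether: the activated sulfoxide cleaves the primary silyl ether selectively and oxidises it in the same flask while the tertiary silyl ether stays; the aldehyde has no α-hydrogen, so C4 cannot epimerise, and it is used without chromatography.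

Step 6
Reactants: 10 furan-3-carbaldehyde; 9 (R)-2-isopropyl-5-methyl-2-(trimethylsilyloxy)hex-5-enal
Product: 13 5-[(1RS,2R)-1-hydroxy-2-isopropyl-5-methyl-2-(trimethylsilyloxy)hex-5-en-1-yl]furan-3-carbaldehyde, via lithium hemiaminal alkoxide 11 (not isolated), via 5-lithiated hemiaminal alkoxide 12 (not isolated)
Conditions: morpholine, n-BuLi, THF, −78 °C; 10; sec-BuLi, −78 °C; 9 (0.7 equiv), −78 °C; aq NH4Cl, −78 °C
Reagents that add atoms: none
Why: Protecting 10 in the flask as its lithium morpholide adduct masks the formyl group and, because the bulky hemiaminal alkoxide shields C2, should direct sec-BuLi to C5 (the known route to 5-substituted 3-furaldehydes); the furyllithium then adds to the non-enolisable aldehyde and work-up releases the formyl group. The new carbinol centre C5 forms as a mixture, which does not matter because it becomes sp2 in step 10, and a shift of the TMS group between the two oxygens at the alkoxide stage is harmless because the group is removed in step 7.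

Step 7
Reactants: 13 5-[(1RS,2R)-1-hydroxy-2-isopropyl-5-methyl-2-(trimethylsilyloxy)hex-5-en-1-yl]furan-3-carbaldehyde
Product: 15 (1RS,2R)-1-[4-(hydroxymethyl)furan-2-yl]-2-isopropyl-5-methylhex-5-ene-1,2-diol, via silyl ether diol 14 (not isolated)
Conditions: NaBH4, MeOH, 0 °C; then K2CO3, rt
Reagents that add atoms: none
Why: Borohydride reduction of the formyl group gives the C14 hydroxymethyl group, and base-catalysed methanolysis of the TMS ether follows in the same flask; the acid-sensitive furylcarbinol never meets acid.

Step 8
Reactants: 15 (1RS,2R)-1-[4-(hydroxymethyl)furan-2-yl]-2-isopropyl-5-methylhex-5-ene-1,2-diol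
Product: 17 6-hydroxy-2-[(3R)-3-hydroxy-2,6-dimethylhept-6-en-3-yl]-5-(hydroxymethyl)-2H-pyran-3(6H)-one, via furan endoperoxide 16 (not isolated)
Conditions: O2, visible light, tetraphenylporphyrin (1 mol%), CH2Cl2, −78 °C; Me2S, −78 °C → rt
Reagents that add atoms: dioxygen, O=O
Why: Achmatowicz oxidative ring expansion in its photooxygenation form: singlet oxygen adds (4+2) to the furan, Me2S reduces the endoperoxide to the Z-enedione, and the C5 hydroxyl closes onto the aldehyde to give the pyranone hemiacetal. Singlet oxygen is chosen because it reacts with the furan far faster than with a 1,1-disubstituted alkene, whereas electrophilic bromine or a hydroxyl-directed metal peroxide could engage the tertiary alcohol and the alkene; the ring C2 and anomeric centres form as mixtures and are erased in step 10.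

Step 9
Reactants: 17 6-hydroxy-2-[(3R)-3-hydroxy-2,6-dimethylhept-6-en-3-yl]-5-(hydroxymethyl)-2H-pyran-3(6H)-one
Product: 18 6-acetoxy-5-(acetoxymethyl)-2-[(3R)-3-hydroxy-2,6-dimethylhept-6-en-3-yl]-2H-pyran-3(6H)-one
Conditions: Ac2O (3 equiv), pyridine, DMAP (5 mol%), CH2Cl2, −20 → 0 °C
Reagents that add atoms: acetic anhydride, CC(=O)OC(C)=O
Why: Standard acetylation of the anomeric and primary allylic hydroxyls; the hindered tertiary hydroxyl on C4 should not react at this temperature, and the open-chain and furanoid forms of 17 funnel through the hemiacetal that acetylates fastest.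

Step 10
Reactants: 18 6-acetoxy-5-(acetoxymethyl)-2-[(3R)-3-hydroxy-2,6-dimethylhept-6-en-3-yl]-2H-pyran-3(6H)-one
Product: 20 14-acetoxy-5α,9α-epoxy-4β-hydroxydauc-7-en-6-one, via 3-oxidopyrylium ylide 19 (not isolated)
Conditions: 2,2,6,6-tetramethylpiperidine (2 equiv), toluene (0.01 M), 60 → 90 °C
Reagents that add atoms: none
Why: The hindered amine removes H5 of 18 and acetate leaves from C9 (vinylogous E1cB) to give the 3-oxidopyrylium ylide 19, whose termini C5 and C9 then add suprafacially and in one concerted step across the tethered C1=C10 alkene; the closest known reaction type is the intramolecular (5+2) cycloaddition of Achmatowicz-derived acetoxypyranones with unactivated alkenes. Ring A closes in a tether-controlled five-membered (5-exo-type) manner when the internal alkene carbon C1 bonds to C5 through C2–C3–C4, and ring B forms as the seven-membered carbocycle of the new 8-oxabicyclo[3.2.1]oct-3-en-2-one when C10 bonds to C9, with the ring oxygen left as the C5–O–C9 bridge. Regiochemistry is fixed by the tether, since only C1 can reach C5. C5 and C9 are set together by the suprafacial addition, and C1 is set by strain: a three-atom tether can only take the exo position on C1, syn to the oxygen bridge, so the C15 methyl ends endo, anti to the bridge, which is the trans ring fusion. The face of the ylide that is attacked, and with it the absolute sense of C1, C5 and C9, is decided by C4: the O4–H···O6 hydrogen bond to the oxido group and allylic 1,3-strain both hold the hydroxyl in the ylide plane beside O6, so the tether rises on one face and the isopropyl group covers the other, and the alkene adds on the tether face, leaving bridge and isopropyl group both α. Toluene keeps that hydrogen bond intact, and the fully substituted C4 (gem-disubstituent effect) together with high dilution should favour cyclisation over dimerisation of the ylide.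

Step 11
Reactants: 20 14-acetoxy-5α,9α-epoxy-4β-hydroxydauc-7-en-6-one
Product: 22 4β,9α-dihydroxy-5α-dauc-8(14)-en-6-one, via bridged exo-methylene ketone 21 (not isolated)
Conditions: SmI2 (5 equiv), THF/MeOH (10:1), −78 °C; aq NaHCO3
Reagents that add atoms: none
Why: Two consecutive two-electron reductions of known type by divalent samarium: the γ-acetoxy enone loses acetate (vinylogous reductive elimination) and the dienolate is protonated at C7 to give the deconjugated ketone 21, whose α-alkoxy ketone unit is then cleaved at C5–O, a bond held parallel to the carbonyl π system; the reverse order would converge on the same product. The C9 oxygen should stay because acetate is by far the better leaving group and, once C8=C14 exists, C9–O is no longer conjugated to the carbonyl. C5 is set by protonation of the enolate on the α-face, by methanol held on the trivalent samarium alkoxide of O9 on the face the oxygen has just left and away from the β-face C15 methyl and 4-hydroxyl; this is also the epimer expected to be more stable, since on ring A C6 is syn to the hydroxyl and not to the isopropyl group.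

Step 12
Reactants: 22 4β,9α-dihydroxy-5α-dauc-8(14)-en-6-one
Product: 23 9α-(tert-butyldimethylsilyloxy)-4β-hydroxy-5α-dauc-8(14)-en-6-one
Conditions: TBSCl, imidazole, DMF, 0 °C → rt
Reagents that add atoms: tert-butyldimethylsilyl chloride, CC(C)(C)[Si](C)(C)Cl
Why: Silylation of the only reactive hydroxyl, the secondary allylic 9-OH; the hindered tertiary 4-OH does not react under these conditions, and this distinguishes O9 from the O6 hydroxyl made next.

Step 13
Reactants: 23 9α-(tert-butyldimethylsilyloxy)-4β-hydroxy-5α-dauc-8(14)-en-6-one
Product: 24 9α-(tert-butyldimethylsilyloxy)-5α-dauc-8(14)-ene-4β,6α-diol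
Conditions: Me4NBH(OAc)3, MeCN/AcOH (1:1), −30 → 0 °C
Reagents that add atoms: none
Why: Hydroxyl-directed reduction of a β-hydroxy ketone (Evans–Saksena type): the 4β-hydroxyl exchanges onto boron and hydride is delivered through a six-membered transition state to the β-face of C6, giving the 6α (equatorial) alcohol, whereas an external hydride would meet the syn-axial C15 methyl on that face. The acidic medium avoids retro-aldol cleavage and migration of the β,γ-alkene.

Step 14
Reactants: 25 vanillic acid
Product: 27 4-(tert-butyldimethylsilyloxy)-3-methoxybenzoic acid, via bis-silylated vanillic acid 26 (not isolated)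
Conditions: TBSCl (2.5 equiv), imidazole, DMF, rt; then AcOH/THF/H2O, rt
Reagents that add atoms: tert-butyldimethylsilyl chloride, CC(C)(C)[Si](C)(C)Cl
Why: Silylation of phenol and carboxyl, then selective hydrolysis of the far more labile silyl ester; the aryl silyl ether is stable to dilute acetic acid.

Step 15
Reactants: 24 9α-(tert-butyldimethylsilyloxy)-5α-dauc-8(14)-ene-4β,6α-diol; 27 4-(tert-butyldimethylsilyloxy)-3-methoxybenzoic acid
Product: 29 6α-[4-(tert-butyldimethylsilyloxy)-3-methoxybenzoyloxy]-9α-(tert-butyldimethylsilyloxy)-5α-dauc-8(14)-en-4β-ol, via mixed anhydride 28 (not isolated)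
Conditions: 27 (2 equiv), 2,4,6-trichlorobenzoyl chloride, Et3N, THF, rt; then 24, DMAP, toluene, rt → 50 °C
Reagents that add atoms: none
Why: Yamaguchi esterification, suited to hindered secondary alcohols: the alcohol attacks the less hindered carbonyl of the mixed anhydride through the acylpyridinium; only the secondary 6-OH reacts because O9 is silylated and the tertiary 4-OH is inert, and C6 is not touched.

Step 16
Reactants: 29 6α-[4-(tert-butyldimethylsilyloxy)-3-methoxybenzoyloxy]-9α-(tert-butyldimethylsilyloxy)-5α-dauc-8(14)-en-4β-ol
Product: 30 (1R,4R,5S,6S,9S)-4β,9α-dihydroxy-6α-(4-hydroxy-3-methoxybenzoyloxy)-5α-dauc-8(14)-ene (CNP0330487.1)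
Conditions: TBAF, AcOH (1:1), THF, 0 °C → rt
Reagents that add atoms: none
Why: Fluoride cleaves the aryl and the secondary alkyl silyl ether in one operation; the acetic acid buffer keeps the medium from becoming basic, so ester migration and alkene isomerisation should not occur.

## Compound list

1 | prop-2-yn-1-ol | C#CCO | starting material
2 | isopropylmagnesium chloride | CC(C)[Mg]Cl | starting material
3 | chloromagnesium (Z)-3-(chloromagnesio)-2-isopropylprop-2-en-1-olate | Cl[Mg]/C=C(\CO[Mg]Cl)C(C)C | intermediate (not isolated)
4 | 2-isopropylprop-2-en-1-ol | C=C(CO)C(C)C | intermediate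
5 | (R)-(2-isopropyloxiran-2-yl)methanol | OC[C@]1(C(C)C)CO1 | intermediate
6 | 2-methylallylmagnesium chloride | C=C(C)C[Mg]Cl | starting material
7 | (R)-2-isopropyl-5-methylhex-5-ene-1,2-diol | C=C(C)CC[C@@](CO)(O)C(C)C | intermediate
8 | (R)-2-isopropyl-5-methyl-1,2-bis(trimethylsilyloxy)hex-5-ene | C=C(C)CC[C@@](CO[Si](C)(C)C)(O[Si](C)(C)C)C(C)C | intermediate
9 | (R)-2-isopropyl-5-methyl-2-(trimethylsilyloxy)hex-5-enal | C=C(C)CC[C@@](C=O)(O[Si](C)(C)C)C(C)C | intermediate
10 | furan-3-carbaldehyde | O=Cc1ccoc1 | starting material
11 | lithium (furan-3-yl)(morpholin-4-yl)methanolate | [Li]OC(c1ccoc1)N1CCOCC1 | intermediate (not isolated)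
12 | lithium (5-lithiofuran-3-yl)(morpholin-4-yl)methanolate | [Li]OC(c1coc([Li])c1)N1CCOCC1 | intermediate (not isolated)
13 | 5-[(1RS,2R)-1-hydroxy-2-isopropyl-5-methyl-2-(trimethylsilyloxy)hex-5-en-1-yl]furan-3-carbaldehyde | O=Cc1coc(C(O)[C@@](O[Si](C)(C)C)(CCC(C)=C)C(C)C)c1 | intermediate
14 | (1RS,2R)-1-[4-(hydroxymethyl)furan-2-yl]-2-isopropyl-5-methyl-2-(trimethylsilyloxy)hex-5-en-1-ol | OCc1coc(C(O)[C@@](O[Si](C)(C)C)(CCC(C)=C)C(C)C)c1 | intermediate (not isolated)
15 | (1RS,2R)-1-[4-(hydroxymethyl)furan-2-yl]-2-isopropyl-5-methylhex-5-ene-1,2-diol | OCc1coc(C(O)[C@@](O)(CCC(C)=C)C(C)C)c1 | intermediate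
16 | 2,5-endoperoxide (2,3,7-trioxabicyclo[2.2.1]hept-5-ene) of furan 15 | OCC1=CC2(OOC1O2)C(O)[C@@](O)(CCC(C)=C)C(C)C | intermediate (not isolated)
17 | 6-hydroxy-2-[(3R)-3-hydroxy-2,6-dimethylhept-6-en-3-yl]-5-(hydroxymethyl)-2H-pyran-3(6H)-one (mixture at ring C2 and C6) | OCC1=CC(=O)C(OC1O)[C@@](O)(CCC(C)=C)C(C)C | intermediate
18 | 6-acetoxy-5-(acetoxymethyl)-2-[(3R)-3-hydroxy-2,6-dimethylhept-6-en-3-yl]-2H-pyran-3(6H)-one (mixture at ring C2 and C6) | CC(=O)OCC1=CC(=O)C(OC1OC(C)=O)[C@@](O)(CCC(C)=C)C(C)C | intermediate
19 | 5-(acetoxymethyl)-2-[(3R)-3-hydroxy-2,6-dimethylhept-6-en-3-yl]pyrylium-3-olate | CC(=O)OCc1c[o+]c(c([O-])c1)[C@@](O)(CCC(C)=C)C(C)C | intermediate (not isolated)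
20 | 14-acetoxy-5α,9α-epoxy-4β-hydroxydauc-7-en-6-one | CC(=O)OCC1=CC(=O)[C@]23[C@](C)(CC[C@@]2(O)C(C)C)C[C@@H]1O3 | intermediate
21 | 5α,9α-epoxy-4β-hydroxydauc-8(14)-en-6-one | C=C1CC(=O)[C@]23[C@](C)(CC[C@@]2(O)C(C)C)C[C@@H]1O3 | intermediate (not isolated)
22 | 4β,9α-dihydroxy-5α-dauc-8(14)-en-6-one | C=C1CC(=O)[C@@H]2[C@](C)(CC[C@@]2(O)C(C)C)C[C@@H]1O | intermediate
23 | 9α-(tert-butyldimethylsilyloxy)-4β-hydroxy-5α-dauc-8(14)-en-6-one | C=C1CC(=O)[C@@H]2[C@](C)(CC[C@@]2(O)C(C)C)C[C@@H]1O[Si](C)(C)C(C)(C)C | intermediate
24 | 9α-(tert-butyldimethylsilyloxy)-5α-dauc-8(14)-ene-4β,6α-diol | C=C1C[C@H](O)[C@@H]2[C@](C)(CC[C@@]2(O)C(C)C)C[C@@H]1O[Si](C)(C)C(C)(C)C | intermediate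
25 | vanillic acid | COc1cc(C(=O)O)ccc1O | starting material
26 | tert-butyldimethylsilyl 4-(tert-butyldimethylsilyloxy)-3-methoxybenzoate | COc1cc(C(=O)O[Si](C)(C)C(C)(C)C)ccc1O[Si](C)(C)C(C)(C)C | intermediate (not isolated)
27 | 4-(tert-butyldimethylsilyloxy)-3-methoxybenzoic acid | COc1cc(C(=O)O)ccc1O[Si](C)(C)C(C)(C)C | intermediate
28 | 4-(tert-butyldimethylsilyloxy)-3-methoxybenzoic 2,4,6-trichlorobenzoic anhydride | COc1cc(C(=O)OC(=O)c2c(Cl)cc(Cl)cc2Cl)ccc1O[Si](C)(C)C(C)(C)C | intermediate (not isolated)
29 | 6α-[4-(tert-butyldimethylsilyloxy)-3-methoxybenzoyloxy]-9α-(tert-butyldimethylsilyloxy)-5α-dauc-8(14)-en-4β-ol | C=C1C[C@H](OC(=O)c2ccc(O[Si](C)(C)C(C)(C)C)c(OC)c2)[C@@H]2[C@](C)(CC[C@@]2(O)C(C)C)C[C@@H]1O[Si](C)(C)C(C)(C)C | intermediate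
30 | (1R,4R,5S,6S,9S)-4β,9α-dihydroxy-6α-(4-hydroxy-3-methoxybenzoyloxy)-5α-dauc-8(14)-ene | C=C1C[C@H](OC(=O)c2ccc(O)c(OC)c2)[C@@H]2[C@](C)(CC[C@@]2(O)C(C)C)C[C@@H]1O | target

## Step count and least certain steps

Total step count: 16. Longest linear sequence: 15 steps (steps 1–13, 15 and 16, from 1); step 14 is a one-step side branch.

**Step 10 (key step).** The most likely failure is loss of facial discrimination. If the internal hydrogen bond between the 4-hydroxyl and the oxido group is broken by the medium or the ammonium counter-ion, the conformer with the isopropyl group beside the oxido oxygen can react and give the diastereomeric bridge. A second concern is dimerisation of the ylide, because the alkene is unactivated and must form a quaternary carbon. The fallback replaces hydrogen-bond control by steric control and removes the free hydroxyl from the ylide. It sets out from 18: silylation with N-(trimethylsilyl)imidazole (CH2Cl2, rt) gives the 4-O-trimethylsilyl acetoxypyranone F1. The same amine-induced cycloaddition then gives the 4-O-trimethylsilyl cycloadduct F2, with the small oxygen atom of the silyloxy group beside the oxido oxygen and the isopropyl group on the far face. Citric acid in MeOH removes the silyl group and the route is rejoined at 20.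

**Step 11.** The most likely failure is protonation of the C5 enolate on the β-face, giving the cis ring fusion, because the two faces are flanked by groups of similar size and C5 cannot be equilibrated later without moving the β,γ-alkene. A related risk is loss of the C9 oxygen by vinylogous cleavage before acetate has left. The fallback separates the two reductions and shields the β-face. It sets out from 20: Zn dust, NH4Cl, THF/MeOH, 0 °C removes only the allylic acetate (an ether bridge is inert to zinc) and gives 21, now isolated. N-(Trimethylsilyl)imidazole converts 21 into its 4-O-trimethylsilyl ether F3, whose silyloxy group together with C15 blocks the β-face of C5. SmI2 (2.5 equiv), THF/MeOH, −78 °C then cleaves only C5–O, since C9–O is no longer conjugated, and gives the 4-O-trimethylsilyl hydroxy ketone F4. Citric acid in MeOH returns the route to 22.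

**Step 13.** The most likely failure is that the hindered tertiary hydroxyl does not exchange onto boron, so that hydride arrives externally on the α-face, or not at all, and the C6 epimer forms. The fallback uses that epimer. It sets out from 23: NaBH4, CeCl3·7H2O, MeOH, −40 °C gives the 6β-alcohol F5. Mitsunobu esterification of F5 with acid 27 (PPh3, DIAD, toluene, 0 °C → rt) inverts C6 and rejoins the route at 29.

**Step 8.** The most likely failure is diversion of the ring-chain equilibrium: the free hydroxymethyl group can close onto the C6 ketone of the enedione and give a furanoid hemiketal, and a triol can be over-oxidised. The fallback masks that hydroxyl first and uses the bromine-mediated form of the ring expansion. It sets out from 15: Ac2O (1.05 equiv), 2,4,6-collidine, CH2Cl2, −40 °C acetylates only the primary alcohol and gives the monoacetate F6. NBS, NaHCO3, NaOAc, THF/H2O, 0 °C gives the 5-(acetoxymethyl) hemiacetal F7. Ac2O, pyridine, DMAP then rejoins the route at 18.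

**Step 6.** The most likely failure is incomplete or C2-directed deprotonation of the hemiaminal alkoxide, followed by slow addition of an aggregated dianion to a neopentyl-type aldehyde. The fallback fixes the site of metalation with a halogen. It sets out from 9 and purchased methyl 5-bromofuran-3-carboxylate F8. Bromine–magnesium exchange with iPrMgCl·LiCl (THF, −40 °C) gives the furylmagnesium chloride F9, which adds to 9 (−40 → 0 °C) to give the hydroxy ester F10. LiAlH4, THF, 0 °C and then K2CO3, MeOH reduce the ester and remove the silyl group, and the route is rejoined at 15.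

## Further compounds

F1 | step 10 | 6-acetoxy-5-(acetoxymethyl)-2-[(3R)-2,6-dimethyl-3-(trimethylsilyloxy)hept-6-en-3-yl]-2H-pyran-3(6H)-one | CC(=O)OCC1=CC(=O)C(OC1OC(C)=O)[C@@](O[Si](C)(C)C)(CCC(C)=C)C(C)C
F2 | step 10 | 14-acetoxy-5α,9α-epoxy-4β-(trimethylsilyloxy)dauc-7-en-6-one | CC(=O)OCC1=CC(=O)[C@]23[C@](C)(CC[C@@]2(O[Si](C)(C)C)C(C)C)C[C@@H]1O3
F3 | step 11 | 5α,9α-epoxy-4β-(trimethylsilyloxy)dauc-8(14)-en-6-one | C=C1CC(=O)[C@]23[C@](C)(CC[C@@]2(O[Si](C)(C)C)C(C)C)C[C@@H]1O3
F4 | step 11 | 9α-hydroxy-4β-(trimethylsilyloxy)-5α-dauc-8(14)-en-6-one | C=C1CC(=O)[C@@H]2[C@](C)(CC[C@@]2(O[Si](C)(C)C)C(C)C)C[C@@H]1O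
F5 | step 13 | 9α-(tert-butyldimethylsilyloxy)-5α-dauc-8(14)-ene-4β,6β-diol | C=C1C[C@@H](O)[C@@H]2[C@](C)(CC[C@@]2(O)C(C)C)C[C@@H]1O[Si](C)(C)C(C)(C)C
F6 | step 8 | {5-[(1RS,2R)-1,2-dihydroxy-2-isopropyl-5-methylhex-5-en-1-yl]furan-3-yl}methyl acetate | CC(=O)OCc1coc(C(O)[C@@](O)(CCC(C)=C)C(C)C)c1
F7 | step 8 | 5-(acetoxymethyl)-6-hydroxy-2-[(3R)-3-hydroxy-2,6-dimethylhept-6-en-3-yl]-2H-pyran-3(6H)-one | CC(=O)OCC1=CC(=O)C(OC1O)[C@@](O)(CCC(C)=C)C(C)C
F8 | step 6 | methyl 5-bromofuran-3-carboxylate (purchased) | COC(=O)c1coc(Br)c1
F9 | step 6 | [4-(methoxycarbonyl)furan-2-yl]magnesium chloride | COC(=O)c1coc([Mg]Cl)c1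
F10 | step 6 | methyl 5-[(1RS,2R)-1-hydroxy-2-isopropyl-5-methyl-2-(trimethylsilyloxy)hex-5-en-1-yl]furan-3-carboxylate | COC(=O)c1coc(C(O)[C@@](O[Si](C)(C)C)(CCC(C)=C)C(C)C)c1
A1 | alternative 1 | (R)-tert-butyl[2-(3-isopropyl-1-methylcyclopent-2-en-1-yl)ethoxy]dimethylsilane | CC(C)C1=C[C@](C)(CC1)CCO[Si](C)(C)C(C)(C)C
A2 | alternative 1 | (S)-8-(tert-butyldimethylsilyloxy)-2,6-dimethyloctan-3-one | CC(C)C(=O)CC[C@H](C)CCO[Si](C)(C)C(C)(C)C
A3 | alternative 2 | methyl 4β-(triethylsilyloxy)dauca-5,8-dien-14-oate | C1=C(C(=O)OC)CC=C2[C@](C)(CC[C@@]2(O[Si](CC)(CC)CC)C(C)C)C1
A4 | alternative 2 | (R)-triethyl[(1-isopropyl-3-methyl-2-vinylcyclopent-2-en-1-yl)oxy]silane | C=CC1=C(C)CC[C@@]1(O[Si](CC)(CC)CC)C(C)C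
A5 | alternative 2 | methyl 2-diazobut-3-enoate | COC(=O)C(=[N+]=[N-])C=C
A6 | alternative 3 | 3-[2-(tert-butyldimethylsilyloxy)-3-methylbut-3-en-1-yl]-2-(hydroxymethyl)-3-methylcyclopentan-1-one (C1, C5 and C9 configured as in the target) | OC[C@@H]1[C@](C)(CCC1=O)C[C@H](O[Si](C)(C)C(C)(C)C)C(C)=C
A7 | alternative 3 | 3-[2-(tert-butyldimethylsilyloxy)-3-methylbut-3-en-1-yl]cyclopent-2-en-1-one (C9 configured as in the target) | O=C1C=C(CC1)C[C@H](O[Si](C)(C)C(C)(C)C)C(C)=C
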